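Slowness came up first: the chair asked whether 2.5 min was too short, since a share read from an unfinished flask is worth little.

the same everywhere: starting material 0.20 M
- east: partner A 0.90 equiv; partner B 2 equiv; protic impurity 0.023 M; run made earlier
- south-west: partner A 0.90 equiv; partner B 2 equiv; protic impurity 0.041 M; run made earlier
- west: partner A 0.90 equiv; partner B 2 equiv; protic impurity 0.095 M; run made earlier
- Tuesday's: partner A 0.900 equiv; partner B 2.00 equiv; protic impurity 0.0200 M; time 2.5 min
- Saturday's: partner A 0.900 equiv; partner B 2.00 equiv; protic impurity 0.0400 M; time 2.5 min
- Thursday's: partner A 0.900 equiv; partner B 2.00 equiv; protic impurity 0.0800 M; time 2.5 min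

| run | time / min | target / % | homo product / % | side product / % |
|---|---|---|---|---|
| east | 0.200 | 2 | 6 | 10 |
| east | 0.667 | 12 | 12 | 39 |
| east | 1.33 | 19 | 15 | 53 |
| east | 2.00 | 18 | 18 | 58 |
| east | 2.50 | 21 | 16 | 58 |
| south-west | 0.500 | 10 | 11 | 31 |
| south-west | 1.00 | 15 | 16 | 51 |
| south-west | 1.50 | 18 | 21 | 57 |
| south-west | 2.00 | 20 | 17 | 60 |
| south-west | 2.50 | 21 | 17 | 63 |
| west | 0.200 | 1 | 3 | 14 |
| west | 0.417 | 7 | 11 | 26 |
| west | 0.667 | 9 | 16 | 41 |
| west | 1.33 | 16 | 15 | 59 |
| west | 2.50 | 17 | 16 | 66 |

(scatter of a reading: 1.5 percentage points)

- percentages count the starting material that a species holds: one homo product counts as two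
- the numbers in the tables scatter by 1.5 percentage points (one standard deviation)
- "hardly changes" means that all values lie within two and a half points (for a concentration: within two and a half percent of the largest)

The kineticist answered from the totals. Target, homo product and side product together read 95.0 %, 101 % and 99.0 % in the east, south-west and west runs at 2.5 min, against 100 % charged, so she treated these readings as close to an end state.

The process chemist then asked for the selectivity at that end, target over the sum of the three products. It reads 22.1 % in the east run, 20.8 % in the south-west run and 17.2 % in the west run. That is a fall of 4.9 percentage points from east to west, against a scatter of 1.5 points on each reading.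

I proposed a straight line through the east and west runs, with slope 0.685 L mol⁻¹, and called it the share drop: the target share, taken as a fraction, that goes for each further mole per litre of [protic impurity], with the charges of starting material, partner A and partner B held as in these runs and the share read at 2.5 min. The south-west run stayed out of that line, so it could test it. The line gives 20.9 % at 0.041 M, and the run reads 20.8 %.

- share of target in all that became target or homo product or side product for Tuesday's, Saturday's, Thursday's, in this order
- how that number moves from the first to the last of them (hardly changes / rises all the way / rises, then falls / falls all the way / falls, then rises)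

So I committed to 22.3 %, 20.9 % and 18.2 % for Tuesday's, Saturday's and Thursday's.

The forecast gave 21.5 %, 20.2 % and 18 %, falls all the way, lower than mine at each of the points, and its maker argued: “Impurity only moderately tilts selectivity toward side product”.

The flask gives 22.5 %, 21.0 % and 17.9 % for Tuesday's, Saturday's and Thursday's: falls all the way.

    partner B + partner A → second intermediate (k = 0.130 L mol⁻¹ s⁻¹)
    open intermediate + second intermediate → target (k = 0.140 L mol⁻¹ s⁻¹)
    partner A + protic impurity → quenched reagent (k = 1.10 L mol⁻¹ s⁻¹)
    open intermediate → side product (k = 0.0260 s⁻¹)
    2 open intermediate → homo product (k = 0.0570 L mol⁻¹ s⁻¹)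
    starting material + partner B → open intermediate (k = 0.320 L mol⁻¹ s⁻¹)

At 2.50 min, Thursday's holds 0.0616 M of second intermediate and 0.0788 M of quenched reagent, where Tuesday's holds 0.0968 M and 0.0200 M. Start from Saturday's 21.0 % and apply the share drop of 0.685 L mol⁻¹ across the further 0.0400 M of [protic impurity]: that gives 18.3 % for Thursday's, which stands at 17.9 %.

The numbers in the tables stem from a simulated flask from invented constants; scatter was added.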